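**Retrosynthetic overview**

1. The target is a cis-fused hydroazulene: five-membered ring C1–C2=C3–C4(OH)(Me)–C5, seven-membered ring C5–C6(OH)–C7(side chain)–C8–C9(OH)–C10(=C18H2)–C1 (C1 and C5 are the ring-fusion CH atoms; side chain C11(Me)–C12(OAc)–C13(OAc)–C14=C15Me2).
2. Enabling feature: the exocyclic methylene C10=C18 sits on the seven-membered-ring carbon next to fusion atom C1, and oxygenated C6 and C7 lie next to fusion atom C5. The bonds C1–C5 and C9–C10 therefore map onto an intramolecular [5+2] cycloaddition of a terminal allene (C18=C10=C1) with a 2-siloxy-vinylcyclopropane (C5=C6(OSi)–C7, ring CH2 groups C8/C9) across the tether C2–C3–C4.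
3. Ring order: both rings form in that one step from acyclic 15 (five-membered ring by C1–C5, then seven-membered ring by C9–C10). Afterwards: enol ether → C6 ketone → 6β-OH, SeO2 hydroxylation at C9, elimination of the C3 pivalate handle to C2=C3, and completion of the side chain by chelation-controlled isobutenyl addition and acetylation.
4. 15 is assembled linearly from crotonaldehyde diethyl acetal (C11–C13), cyclopropanecarbonitrile (C6–C9), methyl pyruvate (C3, C4, 4-Me), propargyl bromide and formaldehyde (C2, C1, C10, C18). Stereocontrol: Shi epoxidation (C11, C12), copper–bisoxazoline Mukaiyama aldol (C4), Felkin–Anh propargylation (C3, sacrificial).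

Key step: step 12

Remark: numbering as above; α is the face of the bicycle carrying H1 and H5, β the opposite face; TBS = tert-butyldimethylsilyl, PMB = 4-methoxybenzyl, Piv = pivaloyl; "side chain A" = (2R,3S)-4,4-diethoxy-3-(PMB-oxy)butan-2-yl (C11–C13); the fructose-derived epoxidation catalyst is assumed to show its usual facial preference with the acetal-substituted E-alkene.

**Route**

Step 1
Reactants: 1 (E)-1,1-diethoxybut-2-ene
Product: 2 (2S,3R)-2-(diethoxymethyl)-3-methyloxirane
Conditions: D-fructose-derived ketone catalyst (30 mol %), Oxone (2KHSO5·KHSO4·K2SO4), K2CO3, Bu4NHSO4, MeCN/CH2(OMe)2/aq. Na2B4O7, 0 °C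
Reagents that add atoms: potassium peroxymonosulfate [K+].[O-]S(=O)(=O)OO
Why: Shi asymmetric epoxidation (chiral dioxirane, spiro transition state) sets C11 and C12 together, the E-alkene giving the trans-epoxide and the D-fructose-derived catalyst the (2S,3R) enantiomer by analogy with other E-disubstituted alkenes.

Step 2
Reactants: 2 (2S,3R)-2-(diethoxymethyl)-3-methyloxirane; 3 cyclopropanecarbonitrile
Product: 4 1-[(2R,3S)-4,4-diethoxy-3-hydroxybutan-2-yl]cyclopropane-1-carbonitrile
Conditions: LiN(i-Pr)2, THF, −78 °C; then 2, DMPU, −78 °C → rt; aq. NH4Cl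
Reagents that add atoms: none
Why: SN2 epoxide opening by the α-cyano carbanion should occur at the methyl-bearing carbon, away from the bulky and inductively deactivating acetal, with inversion at C11 and retention at C12, so the trans-epoxide gives the syn C11-Me/C12-OH pair and the quaternary cyclopropane carbon C7.

Step 3
Reactants: 4 1-[(2R,3S)-4,4-diethoxy-3-hydroxybutan-2-yl]cyclopropane-1-carbonitrile
Product: 5 1-[side chain A]cyclopropane-1-carbonitrile (PMB ether of 4)
Conditions: NaH, 4-MeOC6H4CH2Cl, Bu4NI (cat.), DMF, 0 °C → rt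
Reagents that add atoms: 4-methoxybenzyl chloride COc1ccc(CCl)cc1
Why: Williamson etherification; the PMB ether is chosen because it later serves as the chelating group in step 20 and is removed oxidatively without touching silyl ethers.

Step 4
Reactants: 5 1-[side chain A]cyclopropane-1-carbonitrile
Product: 6 1-{1-[side chain A]cyclopropyl}ethan-1-one
Conditions: MeLi, Et2O, 0 °C → rt; then aq. citric acid
Reagents that add atoms: methyllithium [Li]C; water O
Why: addition of MeLi to the nitrile stops at the N-lithio ketimine, whose mild hydrolysis should give the methyl ketone (C6 and C5) without affecting the acetal.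

Step 5
Reactants: 6 1-{1-[side chain A]cyclopropyl}ethan-1-one
Product: 7 trimethylsilyl enol ether of 6
Conditions: LiN(i-Pr)2, Me3SiCl, THF, −78 °C
Reagents that add atoms: chlorotrimethylsilane C[Si](C)(C)Cl
Why: kinetic enolisation and O-silylation can only involve the methyl group because C7 is quaternary, giving the terminal enol silane for the Mukaiyama aldol.

Step 6
Reactants: 7 trimethylsilyl enol ether of 6; 8 methyl pyruvate
Product: 10 methyl (2S)-2-hydroxy-2-methyl-4-oxo-4-{1-[side chain A]cyclopropyl}butanoate, via trimethylsilyl ether of the aldol adduct 9 (not isolated)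
Conditions: Cu(OTf)2/(S,S)-t-Bu-bis(oxazoline) (10 mol %), THF, −78 → −40 °C; then 1 M HCl, THF, 0 °C
Reagents that add atoms: none
Why: catalytic enantioselective Mukaiyama aldol addition to pyruvate chelated to divalent copper; the (S,S)-ligand shields one ketone face and should give the (S)-tertiary carbinol C4 under catalyst control, independent of the remote side-chain stereocentres.

Step 7
Reactants: 10 methyl (2S)-2-hydroxy-2-methyl-4-oxo-4-{1-[side chain A]cyclopropyl}butanoate
Product: 11 methyl (2S,3Z)-2,4-bis(TBS-oxy)-2-methyl-4-{1-[side chain A]cyclopropyl}but-3-enoate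
Conditions: TBSOTf (3 equiv), Et3N, CH2Cl2, −20 → 0 °C
Reagents that add atoms: tert-butyldimethylsilyl trifluoromethanesulfonate CC(C)(C)[Si](C)(C)OS(=O)(=O)C(F)(F)F
Why: silyl triflate/amine silylation of the tertiary alcohol plus soft enolisation of the ketone, which is regiospecific (only C5 carries α-hydrogens) and should give the (Z)-enol ether; this masks the ketone for step 8 and is the 2-siloxy-vinylcyclopropane of the key step, while the α-alkoxy acetal should be inert at this temperature.

Step 8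
Reactants: 11 methyl (2S,3Z)-2,4-bis(TBS-oxy)-2-methyl-4-{1-[side chain A]cyclopropyl}but-3-enoate
Product: 12 (2S,3Z)-2,4-bis(TBS-oxy)-2-methyl-4-{1-[side chain A]cyclopropyl}but-3-enal
Conditions: i-Bu2AlH, CH2Cl2, −78 °C
Reagents that add atoms: none
Why: low-temperature DIBAL reduction of the α-siloxy ester should stop at the aldehyde (C3) through the stable tetrahedral aluminium hemiacetal.

Step 9
Reactants: 12 (2S,3Z)-2,4-bis(TBS-oxy)-2-methyl-4-{1-[side chain A]cyclopropyl}but-3-enal
Product: 13 (4R,5S,6Z)-5,7-bis(TBS-oxy)-5-methyl-7-{1-[side chain A]cyclopropyl}hept-6-en-1-yn-4-ol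
Conditions: HC≡CCH2Br, Zn, THF, 0 °C; aq. NH4Cl
Reagents that add atoms: propargyl bromide C#CCBr
Why: Barbier propargylation (SE2′ of the allenylzinc species) gives the homopropargylic alcohol; the polar Felkin–Anh model (C4–OSi anti to the nucleophile, attack past the methyl group) should set C3 so that the C3 and C4 oxygens are cis on the later five-membered ring.

Step 10
Reactants: 13 (4R,5S,6Z)-5,7-bis(TBS-oxy)-5-methyl-7-{1-[side chain A]cyclopropyl}hept-6-en-1-yn-4-ol
Product: 14 pivalate ester of 13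
Conditions: PivCl, Et3N, DMAP (cat.), CH2Cl2, rt
Reagents that add atoms: pivaloyl chloride CC(C)(C)C(=O)Cl
Why: standard acylation; the pivalate protects C3–OH through steps 11–16, adds bulk on the α-face for step 12 and marks C3 for later elimination.

Step 11
Reactants: 14 pivalate ester of 13
Product: 15 (5R,6S,7Z)-6,8-bis(TBS-oxy)-6-methyl-8-{1-[side chain A]cyclopropyl}octa-1,2,7-trien-5-yl pivalate
Conditions: (CH2O)n, CuBr (30 mol %), i-Pr2NH, 1,4-dioxane, reflux
Reagents that add atoms: formaldehyde (as paraformaldehyde) C=O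
Why: Crabbé homologation (Mannich reaction of the terminal alkyne, then copper-mediated hydride transfer with loss of an imine) should convert the alkyne into the terminal allene C18=C10=C1.

Step 12
Reactants: 15 (5R,6S,7Z)-6,8-bis(TBS-oxy)-6-methyl-8-{1-[side chain A]cyclopropyl}octa-1,2,7-trien-5-yl pivalate
Product: 16 cis-hydroazulene cycloadduct (1α-H, 5α-H, 3α-OPiv, 4α-OTBS, 4β-Me, enol ether C6(OTBS)=C7, side chain A on C7, 10-methylidene)
Conditions: [Rh(CO)2Cl]2 (5 mol %), ClCH2CH2Cl, 80 °C
Reagents that add atoms: none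
Why: Monovalent rhodium should open the vinylcyclopropane oxidatively to a σ-alkyl/π-allyl rhodacycle (Rh–C9, allyl C5–C6–C7), the internal π-bond C1=C10 of the tethered allene inserts at allyl terminus C5 to make the C1–C5 bond, and C9–C10 reductive elimination releases 16; the closest known reaction type is the rhodium-catalysed intramolecular [5+2] cycloaddition of vinylcyclopropanes with tethered terminal allenes, which engages the internal allene double bond and gives cis-fused bicyclo[5.3.0]decenes carrying an exocyclic methylene. The five-membered ring closes by C1–C5 formation through the three-atom tether C2–C3–C4 (exo carbometalation of the allene), and the seven-membered ring closes by C–C reductive elimination (C9–C10) from the eight-membered rhodacycle. C1 and C5 are created together in a suprafacial insertion, so H1 and H5 should end up cis; their absolute sense is relayed from the tether, because C6 should bond on the face of the nascent cyclopentane opposite the two cis-disposed oxygen substituents (4α-OTBS, 3α-OPiv) and syn to the small 4β-methyl group. The step needs (a) reaction at the internal and not the terminal allene π-bond, secured by the tether length and the known preference of [Rh(CO)2Cl]2, (b) no regiochemical choice in cyclopropane cleavage, secured because C7 carries two identical ring CH2 groups, and (c) the (Z)-enol ether geometry with the tether trans to the cyclopropane, secured in step 7. The exocyclic methylene, the masked C6 ketone and the complete ring skeleton are thereby set in one operation from an acyclic precursor.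

Step 13
Reactants: 16 cis-hydroazulene cycloadduct
Product: 17 C6 ketone (7α-H, side chain A 7β; otherwise as 16)
Conditions: HF·pyridine, pyridine, THF, 0 °C
Reagents that add atoms: none
Why: fluoride-induced cleavage of the silyl enol ether is much faster than that of the tertiary alkyl TBS ether, and the enol should be protonated at C7 from the convex α-face, placing the side chain β, which is also the thermodynamically preferred cis-2,7-disubstituted cycloheptanone.

Step 14
Reactants: 17 C6 ketone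
Product: 18 6β-alcohol
Conditions: LiBH(s-Bu)3, THF, −78 °C
Reagents that add atoms: none
Why: the bulky hydride should attack the ketone from the α-face, opposite the two β-oriented flanking substituents (five-membered ring carbon C4 on C5, side chain on C7), giving the 6β-alcohol cis to the side chain.

Step 15
Reactants: 18 6β-alcohol
Product: 19 6β,9α-diol
Conditions: SeO2 (20 mol %), t-BuOOH, CH2Cl2, 0 °C → rt
Reagents that add atoms: tert-butyl hydroperoxide CC(C)(C)OO
Why: SeO2 allylic oxidation (ene reaction, then [2,3]-sigmatropic shift) of a 1,1-disubstituted alkene should hydroxylate the ring CH2 (C9) in preference to the tertiary C1–H and keep the double bond exocyclic, with oxygen delivered to the α-face away from the β-side chain on C7; no other reactive alkene is present at this stage.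

Step 16
Reactants: 19 6β,9α-diol
Product: 20 6β,9α-bis(TBS) ether
Conditions: TBSOTf, 2,6-lutidine, CH2Cl2, −78 °C
Reagents that add atoms: tert-butyldimethylsilyl trifluoromethanesulfonate CC(C)(C)[Si](C)(C)OS(=O)(=O)C(F)(F)F
Why: standard silylation of the two secondary alcohols, needed so that only C3–OH is free in step 18 and only the side-chain diol is acetylated in step 22.

Step 17
Reactants: 20 6β,9α-bis(TBS) ether
Product: 21 3α-alcohol (pivalate removed)
Conditions: i-Bu2AlH, CH2Cl2, −78 °C
Reagents that add atoms: none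
Why: reductive ester cleavage at low temperature frees C3–OH without the basic alkoxide conditions that could move the neighbouring C4 silyl group.

Step 18
Reactants: 21 3α-alcohol
Product: 22 cyclopentene (C2=C3) with 4α-OTBS, 6β-OTBS, 9α-OTBS and side chain A
Conditions: Martin sulfurane (Ph2S[OC(CF3)2Ph]2), CH2Cl2, 0 °C → rt
Reagents that add atoms: none
Why: sulfurane-mediated dehydration of a secondary alcohol; elimination can only go towards C2 because C4 is quaternary, so the C2=C3 double bond should form regiospecifically next to the already correct C4 carbinol centre.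

Step 19
Reactants: 22 cyclopentene
Product: 23 C13 aldehyde (12-OPMB)
Conditions: Et3SiOTf, 2,4,6-collidine, CH2Cl2, 0 °C; then H2O
Reagents that add atoms: water O
Why: silyl triflate/collidine acetal cleavage (via a collidinium salt hydrolysed on work-up) should unmask the aldehyde under non-acidic conditions that leave the TBS ethers, the tertiary allylic ether and the skipped diene intact.

Step 20
Reactants: 23 C13 aldehyde
Product: 24 (13S)-allylic alcohol carrying the 2-methylprop-1-enyl group
Conditions: Me2C=CHMgBr, MgBr2·OEt2, CH2Cl2, −78 °C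
Reagents that add atoms: 2-methylprop-1-enylmagnesium bromide CC(C)=C[Mg]Br
Why: Grignard addition to an α-alkoxy aldehyde under Cram chelation control (magnesium bridging the aldehyde and PMB-ether oxygens) should bring the nucleophile in opposite the C11 branch and give the 12,13-syn product.

Step 21
Reactants: 24 (13S)-allylic alcohol
Product: 25 12,13-diol
Conditions: DDQ, CH2Cl2/pH 7 buffer, 0 °C
Reagents that add atoms: none
Why: oxidative cleavage of the PMB ether by DDQ is fast at 0 °C and leaves silyl ethers and alkenes untouched.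

Step 22
Reactants: 25 12,13-diol
Product: 26 12,13-diacetate (4α, 6β, 9α tris-TBS ether of the target)
Conditions: Ac2O, pyridine, DMAP (cat.), CH2Cl2, rt
Reagents that add atoms: acetic anhydride CC(=O)OC(C)=O
Why: standard acetylation; only the two side-chain hydroxyls are free, so the acetates should go on exactly where the target has them.

Step 23
Reactants: 26 12,13-diacetate
Product: 27 target
Conditions: HF·pyridine, pyridine, THF, 0 °C → rt
Reagents that add atoms: none
Why: buffered fluoride desilylation should remove the three TBS groups without acetate migration or cleavage.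

**Compound list**

1 | (E)-1,1-diethoxybut-2-ene | C/C=C/C(OCC)OCC | starting material
2 | (2S,3R)-2-(diethoxymethyl)-3-methyloxirane | CCOC(OCC)[C@H]1O[C@@H]1C | intermediate
3 | cyclopropanecarbonitrile | N#CC1CC1 | starting material
4 | 1-[(2R,3S)-4,4-diethoxy-3-hydroxybutan-2-yl]cyclopropane-1-carbonitrile | N#CC1(CC1)[C@@H](C)[C@H](O)C(OCC)OCC | intermediate
5 | 1-[(2R,3S)-4,4-diethoxy-3-(4-methoxybenzyloxy)butan-2-yl]cyclopropane-1-carbonitrile | N#CC1(CC1)[C@@H](C)[C@H](OCc2ccc(OC)cc2)C(OCC)OCC | intermediate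
6 | 1-{1-[(2R,3S)-4,4-diethoxy-3-(4-methoxybenzyloxy)butan-2-yl]cyclopropyl}ethan-1-one | CC(=O)C1(CC1)[C@@H](C)[C@H](OCc2ccc(OC)cc2)C(OCC)OCC | intermediate
7 | trimethylsilyl enol ether of 6 | C=C(O[Si](C)(C)C)C1(CC1)[C@@H](C)[C@H](OCc2ccc(OC)cc2)C(OCC)OCC | intermediate
8 | methyl pyruvate | CC(=O)C(=O)OC | starting material
9 | methyl (2S)-2-methyl-4-oxo-2-(trimethylsilyloxy)-4-{1-[side chain A]cyclopropyl}butanoate | COC(=O)[C@@](CC(=O)C1(CC1)[C@@H](C)[C@H](OCc2ccc(OC)cc2)C(OCC)OCC)(C)O[Si](C)(C)C | intermediate (not isolated)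
10 | methyl (2S)-2-hydroxy-2-methyl-4-oxo-4-{1-[side chain A]cyclopropyl}butanoate | COC(=O)[C@@](CC(=O)C1(CC1)[C@@H](C)[C@H](OCc2ccc(OC)cc2)C(OCC)OCC)(C)O | intermediate
11 | methyl (2S,3Z)-2,4-bis(TBS-oxy)-2-methyl-4-{1-[side chain A]cyclopropyl}but-3-enoate | COC(=O)[C@@](/C=C(\O[Si](C)(C)C(C)(C)C)C1(CC1)[C@@H](C)[C@H](OCc2ccc(OC)cc2)C(OCC)OCC)(C)O[Si](C)(C)C(C)(C)C | intermediate
12 | (2S,3Z)-2,4-bis(TBS-oxy)-2-methyl-4-{1-[side chain A]cyclopropyl}but-3-enal | O=C[C@@](/C=C(\O[Si](C)(C)C(C)(C)C)C1(CC1)[C@@H](C)[C@H](OCc2ccc(OC)cc2)C(OCC)OCC)(C)O[Si](C)(C)C(C)(C)C | intermediate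
13 | (4R,5S,6Z)-5,7-bis(TBS-oxy)-5-methyl-7-{1-[side chain A]cyclopropyl}hept-6-en-1-yn-4-ol | C#CC[C@@H](O)[C@@](/C=C(\O[Si](C)(C)C(C)(C)C)C1(CC1)[C@@H](C)[C@H](OCc2ccc(OC)cc2)C(OCC)OCC)(C)O[Si](C)(C)C(C)(C)C | intermediate
14 | (4R,5S,6Z)-5,7-bis(TBS-oxy)-5-methyl-7-{1-[side chain A]cyclopropyl}hept-6-en-1-yn-4-yl pivalate | C#CC[C@@H](OC(=O)C(C)(C)C)[C@@](/C=C(\O[Si](C)(C)C(C)(C)C)C1(CC1)[C@@H](C)[C@H](OCc2ccc(OC)cc2)C(OCC)OCC)(C)O[Si](C)(C)C(C)(C)C | intermediate
15 | (5R,6S,7Z)-6,8-bis(TBS-oxy)-6-methyl-8-{1-[side chain A]cyclopropyl}octa-1,2,7-trien-5-yl pivalate | C=C=CC[C@@H](OC(=O)C(C)(C)C)[C@@](/C=C(\O[Si](C)(C)C(C)(C)C)C1(CC1)[C@@H](C)[C@H](OCc2ccc(OC)cc2)C(OCC)OCC)(C)O[Si](C)(C)C(C)(C)C | intermediate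
16 | cis-hydroazulene cycloadduct: 1α-H, 5α-H, 3α-OPiv, 4α-OTBS, 4β-Me, C6(OTBS)=C7, side chain A on C7, 10-methylidene | C=C1CCC([C@@H](C)[C@H](OCc3ccc(OC)cc3)C(OCC)OCC)=C(O[Si](C)(C)C(C)(C)C)[C@@H]2[C@H]1C[C@@H](OC(=O)C(C)(C)C)[C@@]2(C)O[Si](C)(C)C(C)(C)C | intermediate
17 | 6-ketone: as 16 with C6=O, 7α-H, side chain A 7β | C=C1CC[C@@H]([C@@H](C)[C@H](OCc3ccc(OC)cc3)C(OCC)OCC)C(=O)[C@@H]2[C@H]1C[C@@H](OC(=O)C(C)(C)C)[C@@]2(C)O[Si](C)(C)C(C)(C)C | intermediate
18 | 6β-alcohol of 17 | C=C1CC[C@@H]([C@@H](C)[C@H](OCc3ccc(OC)cc3)C(OCC)OCC)[C@@H](O)[C@@H]2[C@H]1C[C@@H](OC(=O)C(C)(C)C)[C@@]2(C)O[Si](C)(C)C(C)(C)C | intermediate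
19 | 6β,9α-diol (3α-OPiv, 4α-OTBS) | C=C1[C@H](O)C[C@@H]([C@@H](C)[C@H](OCc3ccc(OC)cc3)C(OCC)OCC)[C@@H](O)[C@@H]2[C@H]1C[C@@H](OC(=O)C(C)(C)C)[C@@]2(C)O[Si](C)(C)C(C)(C)C | intermediate
20 | 6β,9α-bis(TBS) ether of 19 | C=C1[C@H](O[Si](C)(C)C(C)(C)C)C[C@@H]([C@@H](C)[C@H](OCc3ccc(OC)cc3)C(OCC)OCC)[C@@H](O[Si](C)(C)C(C)(C)C)[C@@H]2[C@H]1C[C@@H](OC(=O)C(C)(C)C)[C@@]2(C)O[Si](C)(C)C(C)(C)C | intermediate
21 | 3α-alcohol (4α, 6β, 9α tris-TBS ether) | C=C1[C@H](O[Si](C)(C)C(C)(C)C)C[C@@H]([C@@H](C)[C@H](OCc3ccc(OC)cc3)C(OCC)OCC)[C@@H](O[Si](C)(C)C(C)(C)C)[C@@H]2[C@H]1C[C@@H](O)[C@@]2(C)O[Si](C)(C)C(C)(C)C | intermediate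
22 | Δ2-cyclopentene (4α, 6β, 9α tris-TBS ether, side chain A) | C=C1[C@H](O[Si](C)(C)C(C)(C)C)C[C@@H]([C@@H](C)[C@H](OCc3ccc(OC)cc3)C(OCC)OCC)[C@@H](O[Si](C)(C)C(C)(C)C)[C@@H]2[C@H]1C=C[C@@]2(C)O[Si](C)(C)C(C)(C)C | intermediate
23 | C13 aldehyde: side chain (2R,3S)-3-(PMB-oxy)-4-oxobutan-2-yl | C=C1[C@H](O[Si](C)(C)C(C)(C)C)C[C@@H]([C@@H](C)[C@H](OCc3ccc(OC)cc3)C=O)[C@@H](O[Si](C)(C)C(C)(C)C)[C@@H]2[C@H]1C=C[C@@]2(C)O[Si](C)(C)C(C)(C)C | intermediate
24 | allylic alcohol: side chain (2R,3S,4S)-4-hydroxy-3-(PMB-oxy)-6-methylhept-5-en-2-yl | C=C1[C@H](O[Si](C)(C)C(C)(C)C)C[C@@H]([C@@H](C)[C@H](OCc3ccc(OC)cc3)[C@H](C=C(C)C)O)[C@@H](O[Si](C)(C)C(C)(C)C)[C@@H]2[C@H]1C=C[C@@]2(C)O[Si](C)(C)C(C)(C)C | intermediate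
25 | diol: side chain (2R,3S,4S)-3,4-dihydroxy-6-methylhept-5-en-2-yl | C=C1[C@H](O[Si](C)(C)C(C)(C)C)C[C@@H]([C@@H](C)[C@H](O)[C@H](C=C(C)C)O)[C@@H](O[Si](C)(C)C(C)(C)C)[C@@H]2[C@H]1C=C[C@@]2(C)O[Si](C)(C)C(C)(C)C | intermediate
26 | diacetate: 4α, 6β, 9α tris-TBS ether of the target | C=C1[C@H](O[Si](C)(C)C(C)(C)C)C[C@@H]([C@@H](C)[C@H](OC(C)=O)[C@H](C=C(C)C)OC(C)=O)[C@@H](O[Si](C)(C)C(C)(C)C)[C@@H]2[C@H]1C=C[C@@]2(C)O[Si](C)(C)C(C)(C)C | intermediate
27 | target: cis-hydroazulene-4α,6β,9α-triol (1α-H, 5α-H, 4β-Me, C2=C3, 10-methylidene) with 7β-[(2R,3S,4S)-3,4-diacetoxy-6-methylhept-5-en-2-yl] | C=C1[C@H](O)C[C@@H]([C@@H](C)[C@H](OC(C)=O)[C@H](C=C(C)C)OC(C)=O)[C@@H](O)[C@@H]2[C@H]1C=C[C@@]2(C)O | target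

**Step count and risks**

Total step count: 23. Longest linear sequence: 23 steps (1 → 27); compounds 3 and 8 and all other reagents are commercial inputs.

Steps most likely to fail:

Step 12 (key step). What may go wrong: oxidative ring-opening of the crowded, fully substituted siloxy-vinylcyclopropane may be slower than rhodium-induced oligomerisation or isomerisation of the terminal allene. Fallback (alkyne as the two-carbon partner, then reductive allylic transposition): setting out from 14, deprotonation of the alkyne (n-BuLi, THF, −78 °C) and addition to paraformaldehyde should give the propargylic alcohol F1, and Ac2O/pyridine its propargylic acetate F2. [Rh(CO)2Cl]2 (ClCH2CH2Cl, 60 °C) should then give the alkyne–vinylcyclopropane [5+2] adduct F3, the partner class with the broadest precedent, in which C1 is still sp2 (C1=C10). Pd(OAc)2/PBu3/HCO2NH4 (dioxane, 100 °C; Tsuji–Trost formate reduction through a π-allyl complex of zerovalent palladium) should deliver hydride to the more substituted allyl terminus C1 on the less hindered α-face and move the double bond to C10=C18, which returns the route to 16.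

Step 2. What may go wrong: the tertiary cyclopropyl carbanion may open the 2,3-disubstituted epoxide too slowly, so that base-induced isomerisation of the epoxide takes over. Fallback (build the cyclopropane after the C7–C11 bond): from 2, lithioacetonitrile (MeCN, n-BuLi, THF, −78 → 0 °C) should open the epoxide at the same carbon to give the hydroxy nitrile F4, and NaH/4-methoxybenzyl chloride its PMB ether F5. LiN(i-Pr)2 (2.2 equiv) with 1-bromo-2-chloroethane should then give the chloroethyl nitrile F6, which closes in the same flask by 3-exo-tet alkylation to 5.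

Step 15. What may go wrong: oxygen may be delivered to the β-face of C9, or the ene step may abstract the C1 hydrogen instead of a C9 hydrogen. Fallback for the facial problem (oxidation then reduction instead of direct hydroxylation): if 18 gives the 9β-alcohol F7, MnO2 (CH2Cl2, rt) should oxidise this allylic alcohol selectively (the 6-OH is not allylic) to the exo-methylene enone F8, and Luche reduction (NaBH4, CeCl3·7H2O, MeOH, −78 °C) should bring hydride in from the same accessible β-face and give 19.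

Further compounds
F1 | step 12 | (5R,6S,7Z)-6,8-bis(TBS-oxy)-1-hydroxy-6-methyl-8-{1-[side chain A]cyclopropyl}oct-7-en-2-yn-5-yl pivalate | OCC#CC[C@@H](OC(=O)C(C)(C)C)[C@@](/C=C(\O[Si](C)(C)C(C)(C)C)C1(CC1)[C@@H](C)[C@H](OCc2ccc(OC)cc2)C(OCC)OCC)(C)O[Si](C)(C)C(C)(C)C
F2 | step 12 | (5R,6S,7Z)-1-acetoxy-6,8-bis(TBS-oxy)-6-methyl-8-{1-[side chain A]cyclopropyl}oct-7-en-2-yn-5-yl pivalate | CC(=O)OCC#CC[C@@H](OC(=O)C(C)(C)C)[C@@](/C=C(\O[Si](C)(C)C(C)(C)C)C1(CC1)[C@@H](C)[C@H](OCc2ccc(OC)cc2)C(OCC)OCC)(C)O[Si](C)(C)C(C)(C)C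
F3 | step 12 | hydroazulene diene with C1=C10, 10-(acetoxymethyl), C6(OTBS)=C7, 3α-OPiv, 4α-OTBS, 4β-Me, 5α-H, side chain A on C7 | CC(=O)OCC1=C2C[C@@H](OC(=O)C(C)(C)C)[C@@](C)(O[Si](C)(C)C(C)(C)C)[C@@H]2C(O[Si](C)(C)C(C)(C)C)=C([C@@H](C)[C@H](OCc3ccc(OC)cc3)C(OCC)OCC)CC1
F4 | step 2 | (3R,4S)-5,5-diethoxy-4-hydroxy-3-methylpentanenitrile | N#CC[C@@H](C)[C@H](O)C(OCC)OCC
F5 | step 2 | (3R,4S)-5,5-diethoxy-4-(4-methoxybenzyloxy)-3-methylpentanenitrile | N#CC[C@@H](C)[C@H](OCc1ccc(OC)cc1)C(OCC)OCC
F6 | step 2 | (3R,4S)-2-(2-chloroethyl)-5,5-diethoxy-4-(4-methoxybenzyloxy)-3-methylpentanenitrile (C2 epimers) | N#CC(CCCl)[C@@H](C)[C@H](OCc1ccc(OC)cc1)C(OCC)OCC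
F7 | step 15 | 9β-epimer of 19 (6β,9β-diol) | C=C1[C@@H](O)C[C@@H]([C@@H](C)[C@H](OCc3ccc(OC)cc3)C(OCC)OCC)[C@@H](O)[C@@H]2[C@H]1C[C@@H](OC(=O)C(C)(C)C)[C@@]2(C)O[Si](C)(C)C(C)(C)C
F8 | step 15 | 9-oxo-10-methylidene enone (6β-OH, 3α-OPiv, 4α-OTBS) | C=C1C(=O)C[C@@H]([C@@H](C)[C@H](OCc3ccc(OC)cc3)C(OCC)OCC)[C@@H](O)[C@@H]2[C@H]1C[C@@H](OC(=O)C(C)(C)C)[C@@]2(C)O[Si](C)(C)C(C)(C)C
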